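in all of them: starting material 0.10 M; gas phase 46 mM (held); added ligand 12 mM

|  | protic impurity | catalyst | remark | time |
|---|---|---|---|---|
| blue | 0.030 M | 1.2 mM | run made earlier |  |
| green | 0.030 M | 5 mM | run made earlier |  |
| red | 0.045 M | 2.5 mM | run made earlier |  |
| flask | 0.0300 M | 2.5 mM |  | 4.0 min |

| run | time / min | target / % |
|---|---|---|
| blue | 0.167 | 6.0 |
| blue | 0.500 | 13.5 |
| blue | 0.833 | 17.2 |
| blue | 1.33 | 20.8 |
| blue | 2.00 | 22.8 |
| blue | 2.50 | 25.3 |
| blue | 3.00 | 26.1 |
| green | 0.500 | 54.2 |
| green | 1.00 | 61.7 |
| green | 1.33 | 60.8 |
| green | 2.00 | 61.2 |
| green | 2.50 | 62.3 |
| green | 3.00 | 62.4 |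
| red | 0.250 | 17.9 |
| red | 0.500 | 26.5 |
| red | 0.833 | 31.8 |
| red | 1.50 | 35.7 |
| red | 3.00 | 36.9 |

(each reading ± 0.5 percentage points)

- at the start none of the gas phase is in solution

- south-west: doubling the saturation concentration of gas phase, all else as stated
- north-west: doubling the transfer coefficient of the gas phase, all else as stated
- east: doubling the amount of catalyst, all else as stated

- how much target there is at 4.0 min, in percent of the starting material charged
- the change that raises the amount of target at 4.0 min, in percent of the starting material charged most ("none" if none brings more than 2 percentage points) (south-west / north-west / east / none)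
- amount of target at 4.0 min, in percent of the starting material charged, after south-west

**Slow catalyst.** Slowness is what the blue run shows: its target climbs for minutes and flattens near 26.1 %, and we read such a flat end as a partition, as with a substrate shared between an enzyme and a side path, where the catalyst makes target from starting material and dissolved gas while something else takes the remainder.

**Carried quantity.** Blue gives 0.294 mM⁻¹ and green 0.332 mM⁻¹, and their mean, ω = 0.313 mM⁻¹, is what we carry: last target over the remainder of the charge, per unit of catalyst charged, the target odds per catalyst, a kind of selectivity factor. The flask, with 2.5 mM, then has odds of 0.783, which means 43.9 %.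

**First doubt.** The mean hides a spread, but blue's value alone gives 42.4 % and green's 45.4 %, so we accept that error. Red, with more impurity, gives 0.234 mM⁻¹, less than ω, so ω holds at the impurity of blue and green, which this flask shares.

**Second doubt.** A dying catalyst would flatten curves too. Taking the logarithmic measure per catalyst instead, 0.252 mM⁻¹ for blue and 0.196 mM⁻¹ for green, the flask comes to 42.9 %, so our number survives either reading.

**The changes.** East turns the flask into green, a reading of 62.4 %. South-west doubles the saturation concentration, and if we assume that this doubles the odds, an assumption about the side paths as well as about target formation, our rule gives 61.0 %, less than green, so we choose east.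

**The forecast.** It holds that “The plateaus show the catalyst dying rather than the substrate running out”, and it gives 47 %, south-west and 68 %, above our 43.9 % and our 61.0 %.

**The flask.** It gives 42.2 %; the best change is east, gaining 20 percentage points against 14 points for south-west, which reaches 56.4 %.

    gas phase ⇌ dissolved gas, rate k1*(csat - [dissolved gas]) (kL = 2.00 s⁻¹)
    starting material + dissolved gas + catalyst → catalyst + target (k = 10000 M⁻² s⁻¹)
    catalyst + added ligand ⇌ idle complex, settled at all times (K = 5800 M⁻¹)
    starting material + protic impurity → quenched substrate (k = 0.550 M⁻¹ s⁻¹)
    2 starting material → self-condensation product (k = 0.210 M⁻¹ s⁻¹)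

**Shared substrate.** At 0.0230 min the flask's starting material has a half-life of 0.61 min by the making of target against 0.75 min by the loss to quenched substrate, two rates close enough to share it, and at 4.00 min the flask holds 0.0722 % of starting material beside 20.7 % quenched substrate and 37.0 % self-condensation product. Its odds per catalyst come to 0.292 mM⁻¹ against ω of 0.313 mM⁻¹. For the neighbour charged with 0.0010 M of catalyst, ω gives 23.8 %, and that flask holds 22.8 %.

The readings come from a simulation for substances that don't exist; noise was put on by code.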